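**Plan**

1. Retrosynthesis: the cyclohexene ring of the cage is cut at its two σ bonds C(OH)–CH2 and C(O‑ketal)–CH (retro‑[4+2]) and at the prenyl–C bond of the ether‑bearing quaternary carbon (retro‑Claisen), giving a flat 6‑hydroxy‑7,8‑bis(1,1‑dimethylallyloxy)‑1,3‑benzodioxin‑4‑one spiro‑fused to ring A; the spiro C–O(acyl) bond is then cut (retro‑oxa‑Michael) to an aryloxyquinone acid, and the aryl O–quinone bond to a 7‑chloro‑6‑prenylchromene‑5,8‑quinone and a salicylate.
2. Enabling feature: the cage ring C=CH–C(OH)–CH2–CH–C(O) is the Diels–Alder adduct of a 2‑hydroxycyclohexa‑2,4‑dienone (the enol of a 1,2‑diketone, hence the bridgehead OH) with a vinyl group held by an O–CMe2 tether (hence the tetrahydrofuran). The prenyl/tert‑alkoxy pair on one carbon next to the ketone is the mark of an aromatic Claisen shift, and because the lactone ring is a salicylate ketal the substrate can stay aromatic until the last step.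
3. Forward order: pyran ring on the quinone, then prenyl and chloride; tetra‑oxygenated salicylate; diaryl ether; spiro 1,3‑dioxin‑4‑one ring; last, the tetrahydrofuran and cyclohexene rings of the cage in one thermal cascade.
4. Stereochemistry: the spiro ketal carbon comes from a catalyst‑controlled oxa‑Michael addition, the neighbouring CH(prenyl) from thermodynamic protonation, and the four cage centres from relay of the spiro centre in the Claisen step and from the tether in the cycloaddition.

Key step: step 14

Assumption: the configuration of the enolisable CH(prenyl) carbon of ring A in the target (prenyl cis to the lactone oxygen, trans to the ketal ether oxygen) is taken to be the thermodynamically preferred one, so that it is set by equilibration.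

**Route**

Step 1
Reactants: 1 2,6-dimethoxy-1,4-benzoquinone
Product: 2 2-hydroxy-6-methoxy-1,4-benzoquinone
Conditions: NaOH (1.1 equiv), THF/H2O, 0 °C to rt; then 1 M HCl
Reagents that add atoms: sodium hydroxide, [Na+].[OH-]
Why: Hydrolysis of a vinylogous ester by addition–elimination; the hydroxyquinone anion formed first is deactivated toward a second attack, so one methoxy group should remain.

Step 2
Reactants: 2 2-hydroxy-6-methoxy-1,4-benzoquinone; 3 3-methylbut-2-enal
Product: 4 7-methoxy-2,2-dimethyl-2H-chromene-5,8-dione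
Conditions: ethylenediammonium diacetate (10 mol %), CH2Cl2, rt to 40 °C
Reagents that add atoms: none
Why: Knoevenagel condensation at the only nucleophilic CH (next to the hydroxyl) followed by oxa‑6π‑electrocyclisation, the usual pyran annulation of hydroxyquinones with enals; closure onto the oxygen that leaves a para‑quinone is the thermodynamically preferred mode.

Step 3
Reactants: 4 7-methoxy-2,2-dimethyl-2H-chromene-5,8-dione
Product: 5 7-hydroxy-2,2-dimethyl-2H-chromene-5,8-dione
Conditions: NaOH (2 equiv), THF/H2O, rt; then 1 M HCl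
Reagents that add atoms: sodium hydroxide, [Na+].[OH-]
Why: Vinylogous ester hydrolysis (addition–elimination) frees the second hydroxyquinone unit; the chromene is inert to aqueous base.

Step 4
Reactants: 5 7-hydroxy-2,2-dimethyl-2H-chromene-5,8-dione; 6 1-bromo-3-methylbut-2-ene
Product: 7 7-hydroxy-2,2-dimethyl-6-(3-methylbut-2-en-1-yl)-2H-chromene-5,8-dione
Conditions: LiH (1.1 equiv), DMSO, rt; then 6 (1.2 equiv), 0 °C to rt
Reagents that add atoms: none
Why: C‑alkylation of the lithium salt of a 2‑hydroxy‑1,4‑quinone at its single free ring CH, the reaction type that converts lawsone into lapachol.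

Step 5
Reactants: 7 7-hydroxy-2,2-dimethyl-6-(3-methylbut-2-en-1-yl)-2H-chromene-5,8-dione
Product: 8 7-chloro-2,2-dimethyl-6-(3-methylbut-2-en-1-yl)-2H-chromene-5,8-dione
Conditions: (COCl)2 (1.5 equiv), DMF (10 mol %), CH2Cl2, 0 °C to rt
Reagents that add atoms: oxalyl chloride, ClC(=O)C(=O)Cl
Why: The hydroxyquinone is a vinylogous carboxylic acid and is converted into the vinylogous acid chloride by the Vilsmeier reagent, as in acid chloride formation.

Step 6
Reactants: 9 2,3,4-trihydroxybenzoic acid
Product: 10 2-(trimethylsilyl)ethyl 2,3,4-trihydroxybenzoate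
Conditions: 2-(trimethylsilyl)ethanol (1.1 equiv), PPh3, DIAD, THF, 0 °C to rt
Reagents that add atoms: 2-(trimethylsilyl)ethanol, C[Si](C)(C)CCO
Why: Mitsunobu esterification is chemoselective for the carboxylic acid over the less acidic phenols and installs an ester that fluoride removes later without hydrolysis.

Step 7
Reactants: 10 2-(trimethylsilyl)ethyl 2,3,4-trihydroxybenzoate; 11 3-chloro-3-methylbut-1-yne
Product: 12 2-(trimethylsilyl)ethyl 2-hydroxy-3,4-bis(2-methylbut-3-yn-2-yloxy)benzoate
Conditions: 11 (2.5 equiv), K2CO3, KI (cat.), CuI (cat.), acetone, 50 °C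
Reagents that add atoms: none
Why: Copper‑assisted O‑alkylation of phenols with a tertiary propargylic chloride; the 2‑hydroxyl is hydrogen‑bonded to the ester carbonyl and should stay free.

Step 8
Reactants: 12 2-(trimethylsilyl)ethyl 2-hydroxy-3,4-bis(2-methylbut-3-yn-2-yloxy)benzoate
Product: 13 2-(trimethylsilyl)ethyl 2-hydroxy-3,4-bis(2-methylbut-3-en-2-yloxy)benzoate
Conditions: H2 (1 atm), Pd/CaCO3 poisoned with Pb(OAc)2 (Lindlar catalyst), quinoline, EtOAc, rt
Reagents that add atoms: none
Why: Semihydrogenation of the terminal alkynes stops at the vinyl stage on the poisoned catalyst and gives the two 1,1‑dimethylallyl ethers.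

Step 9
Reactants: 13 2-(trimethylsilyl)ethyl 2-hydroxy-3,4-bis(2-methylbut-3-en-2-yloxy)benzoate
Product: 15 2-(trimethylsilyl)ethyl 2,5-dihydroxy-3,4-bis(2-methylbut-3-en-2-yloxy)benzoate, via quinone ester 14 (not isolated)
Conditions: (KSO3)2NO (Fremy's salt, 2.5 equiv), KH2PO4 buffer, acetone/H2O, 0 °C to rt; then Na2S2O4 (aq), EtOAc, rt
Reagents that add atoms: potassium nitrosodisulfonate, [K+].[K+].[O]N(S(=O)(=O)[O-])S(=O)(=O)[O-]
Why: Teuber oxidation of the phenol at its free para position gives the para‑quinone, which dithionite reduces at once to the hydroquinone before the electrophilic ester‑quinone can add nucleophiles.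

Step 10
Reactants: 15 2-(trimethylsilyl)ethyl 2,5-dihydroxy-3,4-bis(2-methylbut-3-en-2-yloxy)benzoate
Product: 16 2-(trimethylsilyl)ethyl 5-[(tert-butyldimethylsilyl)oxy]-2-hydroxy-3,4-bis(2-methylbut-3-en-2-yloxy)benzoate
Conditions: TBSCl (1.05 equiv), imidazole, CH2Cl2, 0 °C
Reagents that add atoms: tert-butyldimethylsilyl chloride, CC(C)(C)[Si](C)(C)Cl
Why: Silyl ether formation should occur at the 5‑hydroxyl only, because the 2‑hydroxyl is hydrogen‑bonded to the ester carbonyl and flanked on both sides.

Step 11
Reactants: 16 2-(trimethylsilyl)ethyl 5-[(tert-butyldimethylsilyl)oxy]-2-hydroxy-3,4-bis(2-methylbut-3-en-2-yloxy)benzoate; 8 7-chloro-2,2-dimethyl-6-(3-methylbut-2-en-1-yl)-2H-chromene-5,8-dione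
Product: 17 2-(trimethylsilyl)ethyl 5-[(tert-butyldimethylsilyl)oxy]-2-{[2,2-dimethyl-6-(3-methylbut-2-en-1-yl)-5,8-dioxo-5,8-dihydro-2H-chromen-7-yl]oxy}-3,4-bis(2-methylbut-3-en-2-yloxy)benzoate
Conditions: NaH (1.0 equiv), THF, 0 °C; then 8, THF/DMF, −20 °C to rt
Reagents that add atoms: none
Why: Nucleophilic vinylic substitution (addition–elimination) of chloride on a 2‑chloroquinone by a phenoxide is the standard route to aryloxyquinones; the silyl ether keeps the para oxygen from reacting or being oxidised by the quinone.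

Step 12
Reactants: 17 2-(trimethylsilyl)ethyl 5-[(tert-butyldimethylsilyl)oxy]-2-{[2,2-dimethyl-6-(3-methylbut-2-en-1-yl)-5,8-dioxo-5,8-dihydro-2H-chromen-7-yl]oxy}-3,4-bis(2-methylbut-3-en-2-yloxy)benzoate
Product: 18 2-{[2,2-dimethyl-6-(3-methylbut-2-en-1-yl)-5,8-dioxo-5,8-dihydro-2H-chromen-7-yl]oxy}-5-hydroxy-3,4-bis(2-methylbut-3-en-2-yloxy)benzoic acid
Conditions: Bu4NF (3 equiv), AcOH (3 equiv), THF, 0 to 40 °C; cold pH 4 work-up
Reagents that add atoms: none
Why: Fluoride cleaves the 2‑(trimethylsilyl)ethyl ester by β‑elimination and the aryl silyl ether in one operation, and the acetic acid buffer protects the base‑sensitive aryloxyquinone.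

Step 13
Reactants: 18 2-{[2,2-dimethyl-6-(3-methylbut-2-en-1-yl)-5,8-dioxo-5,8-dihydro-2H-chromen-7-yl]oxy}-5-hydroxy-3,4-bis(2-methylbut-3-en-2-yloxy)benzoic acid
Product: 19 (2S,6'S)-6-hydroxy-2',2'-dimethyl-6'-(3-methylbut-2-en-1-yl)-7,8-bis(2-methylbut-3-en-2-yloxy)-2'H-spiro[1,3-benzodioxine-2,7'-chromene]-4,5',8'(6'H)-trione
Conditions: quinidine- or quinine-derived 3,5-bis(trifluoromethyl)phenyl squaramide (10 mol %), toluene/CH2Cl2, −30 °C, argon
Reagents that add atoms: none
Why: Proposed new method: the quinuclidine nitrogen of the catalyst takes the proton of the benzoic acid while the squaramide N–H bonds hold the C5 carbonyl of the quinone, so the carboxylate adds within a chiral ion pair to one face of C7 (the β‑carbon of the vinylogous ester, already bearing the aryloxy group) in a 6‑exo‑trig closure, and the enol is then protonated at C6 to the more stable epimer with prenyl trans to the aryl ether oxygen; the spiro centre is thus set by the catalyst (the quinidine or the quinine series is taken as the sense of induction demands) and the neighbouring CH by thermodynamic protonation; the closest known reaction types are the base‑mediated double oxa‑Michael addition of salicylic acids to ynoates that gives 4H‑1,3‑benzodioxin‑4‑ones and the amine–squaramide‑catalysed enantioselective intramolecular oxa‑Michael addition of benzoic acids and phenols to enones.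

Step 14
Reactants: 19 (2S,6'S)-6-hydroxy-2',2'-dimethyl-6'-(3-methylbut-2-en-1-yl)-7,8-bis(2-methylbut-3-en-2-yloxy)-2'H-spiro[1,3-benzodioxine-2,7'-chromene]-4,5',8'(6'H)-trione
Product: 21 target CNP0222516.1, via Claisen dienone 20 (not isolated)
Conditions: degassed toluene (0.01 M), 110 °C, sealed tube, argon
Reagents that add atoms: none
Why: Heating triggers an aromatic Claisen rearrangement of the 1,1‑dimethylallyl ether on C7 of the benzodioxinone (para to the lactone carbonyl and hydrogen‑bonded by the C6 phenol) onto the oxygen‑bearing C8 to give the 2‑hydroxycyclohexa‑2,4‑dienone 20, whose diene C6(OH)=C5–C4a=C8a then adds the vinyl group of the remaining ether in an intramolecular Diels–Alder reaction; the closest known reaction type is the Claisen/Diels–Alder cascade of ortho‑bis(1,1‑dimethylallyloxy)arenes that gives the caged Garcinia xanthones. The cyclohexene ring closes by the [4+2] step itself (bonds C6–CH2 and C8a–CH, across the 2,5‑positions of the dienone), and the tetrahydrofuran ring closes in the same step as the five‑membered ring of the O–CMe2 tether, which also fixes the regiochemistry. The quaternary C8 centre is set in the Claisen step under control of the spiro ketal carbon: the C8 ether, flanked on both sides, must turn out of the arene plane and should turn toward the face that carries the ring A carbonyl arm, so the migrating group on C7 delivers prenyl on the face of the CH(prenyl) arm, which is the relative configuration of the target; the other three cage centres (C–O bridgehead, CH, C–OH bridgehead) follow from the tether, which can reach only the diene face syn to its oxygen. The bridgehead hydroxyl needs neither protection nor later oxidation because the diene is the enol of a 1,2‑diketone. Site selectivity is needed between the two allyl ethers and between the two ortho positions of C7; the unwanted [3,3] shifts are reversible and only dienone 20 is drained by the cycloaddition.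

**Compound list**

1 | 2,6-dimethoxy-1,4-benzoquinone | COC1=CC(=O)C=C(OC)C1=O | starting material
2 | 2-hydroxy-6-methoxy-1,4-benzoquinone | COC1=CC(=O)C=C(O)C1=O | intermediate
3 | 3-methylbut-2-enal | CC(C)=CC=O | starting material
4 | 7-methoxy-2,2-dimethyl-2H-chromene-5,8-dione | COC1=CC(=O)C2=C(OC(C)(C)C=C2)C1=O | intermediate
5 | 7-hydroxy-2,2-dimethyl-2H-chromene-5,8-dione | OC1=CC(=O)C2=C(OC(C)(C)C=C2)C1=O | intermediate
6 | 1-bromo-3-methylbut-2-ene | CC(C)=CCBr | starting material
7 | 7-hydroxy-2,2-dimethyl-6-(3-methylbut-2-en-1-yl)-2H-chromene-5,8-dione | CC(C)=CCC1=C(O)C(=O)C2=C(C=CC(C)(C)O2)C1=O | intermediate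
8 | 7-chloro-2,2-dimethyl-6-(3-methylbut-2-en-1-yl)-2H-chromene-5,8-dione | CC(C)=CCC1=C(Cl)C(=O)C2=C(C=CC(C)(C)O2)C1=O | intermediate
9 | 2,3,4-trihydroxybenzoic acid | OC(=O)c1ccc(O)c(O)c1O | starting material
10 | 2-(trimethylsilyl)ethyl 2,3,4-trihydroxybenzoate | C[Si](C)(C)CCOC(=O)c1ccc(O)c(O)c1O | intermediate
11 | 3-chloro-3-methylbut-1-yne | CC(C)(Cl)C#C | starting material
12 | 2-(trimethylsilyl)ethyl 2-hydroxy-3,4-bis(2-methylbut-3-yn-2-yloxy)benzoate | C[Si](C)(C)CCOC(=O)c1ccc(OC(C)(C)C#C)c(OC(C)(C)C#C)c1O | intermediate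
13 | 2-(trimethylsilyl)ethyl 2-hydroxy-3,4-bis(2-methylbut-3-en-2-yloxy)benzoate | C[Si](C)(C)CCOC(=O)c1ccc(OC(C)(C)C=C)c(OC(C)(C)C=C)c1O | intermediate
14 | quinone ester: 2-(trimethylsilyl)ethyl 4,5-bis(2-methylbut-3-en-2-yloxy)-3,6-dioxocyclohexa-1,4-diene-1-carboxylate | C[Si](C)(C)CCOC(=O)C1=CC(=O)C(OC(C)(C)C=C)=C(OC(C)(C)C=C)C1=O | intermediate
15 | 2-(trimethylsilyl)ethyl 2,5-dihydroxy-3,4-bis(2-methylbut-3-en-2-yloxy)benzoate | C[Si](C)(C)CCOC(=O)c1cc(O)c(OC(C)(C)C=C)c(OC(C)(C)C=C)c1O | intermediate
16 | 2-(trimethylsilyl)ethyl 5-[(tert-butyldimethylsilyl)oxy]-2-hydroxy-3,4-bis(2-methylbut-3-en-2-yloxy)benzoate | C[Si](C)(C)CCOC(=O)c1cc(O[Si](C)(C)C(C)(C)C)c(OC(C)(C)C=C)c(OC(C)(C)C=C)c1O | intermediate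
17 | 2-(trimethylsilyl)ethyl 5-[(tert-butyldimethylsilyl)oxy]-2-{[2,2-dimethyl-6-(3-methylbut-2-en-1-yl)-5,8-dioxo-5,8-dihydro-2H-chromen-7-yl]oxy}-3,4-bis(2-methylbut-3-en-2-yloxy)benzoate | CC(C)=CCC1=C(Oc2c(C(=O)OCC[Si](C)(C)C)cc(O[Si](C)(C)C(C)(C)C)c(OC(C)(C)C=C)c2OC(C)(C)C=C)C(=O)C2=C(C=CC(C)(C)O2)C1=O | intermediate
18 | 2-{[2,2-dimethyl-6-(3-methylbut-2-en-1-yl)-5,8-dioxo-5,8-dihydro-2H-chromen-7-yl]oxy}-5-hydroxy-3,4-bis(2-methylbut-3-en-2-yloxy)benzoic acid | CC(C)=CCC1=C(Oc2c(C(=O)O)cc(O)c(OC(C)(C)C=C)c2OC(C)(C)C=C)C(=O)C2=C(C=CC(C)(C)O2)C1=O | intermediate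
19 | (2S,6'S)-6-hydroxy-2',2'-dimethyl-6'-(3-methylbut-2-en-1-yl)-7,8-bis(2-methylbut-3-en-2-yloxy)-2'H-spiro[1,3-benzodioxine-2,7'-chromene]-4,5',8'(6'H)-trione (spiro ketal carbon S; prenyl on C6' cis to the lactone oxygen O3) | CC(C)=CC[C@H]1C(=O)C2=C(OC(C)(C)C=C2)C(=O)[C@@]12OC(=O)c1cc(O)c(OC(C)(C)C=C)c(OC(C)(C)C=C)c1O2 | intermediate
20 | Claisen dienone: (2S,6'S,8R)-6-hydroxy-2',2'-dimethyl-6',8-bis(3-methylbut-2-en-1-yl)-8-(2-methylbut-3-en-2-yloxy)-2'H,8H-spiro[1,3-benzodioxine-2,7'-chromene]-4,5',7,8'(6'H)-tetrone | CC(C)=CC[C@H]1C(=O)C2=C(OC(C)(C)C=C2)C(=O)[C@@]12OC(=O)C1=C(O2)[C@@](CC=C(C)C)(OC(C)(C)C=C)C(=O)C(O)=C1 | intermediate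
21 | target CNP0222516.1: 4-oxatricyclodecenone cage (bridgehead C–OH R, ring-fusion CH S, quaternary C(prenyl)–O R, bridgehead C–O S) whose bridgehead oxygen and alkene carboxyl close a 1,3-dioxan-4-one that is spiro-fused (S) to C7 of a (6S)-6-prenyl-2,2-dimethyl-6,7-dihydro-2H-chromene-5,8-dione | CC(C)=CC[C@H]1C(=O)C2=C(OC(C)(C)C=C2)C(=O)[C@@]12OC(=O)C1=C[C@]3(O)C[C@H]4C(C)(C)O[C@@](CC=C(C)C)(C3=O)[C@@]14O2 | target

**Count**

Total steps: 14. Longest linear sequence: 9 steps (steps 6–14 from 9; equally steps 1–5 and 11–14 from 1).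

**Steps most likely to fail**

Step 13. The ring closure may proceed without the catalyst (background addition of the acid), or may be reversible by retro‑oxa‑Michael opening, and either process would erode the enantiomeric purity; the induction itself may also be low. The fallback sets out from 18 and gives up asymmetric induction: the ring is closed by the known base‑mediated addition of a salicylic‑type acid to a β‑aryloxy enone (NaHCO3, CuI, MeCN, or catalytic DABCO), which gives 19 together with its mirror image, (2R,6'R)-spiro benzodioxinone ent-19 F1. The enantiomers are separated by preparative HPLC on a chiral stationary phase (amylose tris(3,5-dimethylphenylcarbamate)), and 19 re‑enters the route at step 14.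

Step 14. The remote spiro centre may bias the face of prenyl delivery in the Claisen step only weakly, the rearrangement may take the wrong ether or the wrong ortho position, and the acyl ketal may open thermally. The fallback inverts the order of events and lets the cage control the spiro centre. It sets out from 17, which is heated (toluene, 110 °C) to undergo the same Claisen/Diels–Alder cascade on the achiral aryloxyquinone and gives the racemic caged quinonyl ether, that is the silylated caged ester F2 and its mirror image ent-caged ester F3. These are separated by HPLC on a chiral stationary phase. F2 is desilylated (HF·pyridine, then Bu4NF/AcOH) to the caged acid F4, and catalytic Et3N in CH2Cl2 closes the spiro ring by intramolecular oxa‑Michael addition of the acid to the alkoxyquinone under thermodynamic control of the cage, arriving at 21.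

Step 4. O‑alkylation and double alkylation may compete with C‑alkylation of the ambident hydroxyquinone anion. The fallback sets out from 5 and moves the prenyl group from oxygen to carbon by a sigmatropic shift: O‑alkylation with 11 (K2CO3, KI, CuI, acetone) gives the propargyl ether 2,2-dimethyl-7-(2-methylbut-3-yn-2-yloxy)-2H-chromene-5,8-dione F5; semihydrogenation (H2, Pd/CaCO3 poisoned with Pb(OAc)2, quinoline) gives the allyl ether 2,2-dimethyl-7-(2-methylbut-3-en-2-yloxy)-2H-chromene-5,8-dione F6; warming (toluene, 80 °C) brings about a Claisen rearrangement to the free ring carbon and re‑enolisation, arriving at 7.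

**Further compounds**

F1 | step 13 | (2R,6'R)-6-hydroxy-2',2'-dimethyl-6'-(3-methylbut-2-en-1-yl)-7,8-bis(2-methylbut-3-en-2-yloxy)-2'H-spiro[1,3-benzodioxine-2,7'-chromene]-4,5',8'(6'H)-trione (ent-19) | CC(C)=CC[C@@H]1C(=O)C2=C(OC(C)(C)C=C2)C(=O)[C@]12OC(=O)c1cc(O)c(OC(C)(C)C=C)c(OC(C)(C)C=C)c1O2
F2 | step 14 | silylated caged ester: 2-(trimethylsilyl)ethyl ester of the cage acid configured as in 21, with the bridgehead hydroxyl as its tert-butyldimethylsilyl ether and the bridgehead oxygen bound to C7 of the 6-prenylchromene-5,8-quinone | C[Si](C)(C)CCOC(=O)C1=C[C@]3(O[Si](C)(C)C(C)(C)C)C[C@H]4C(C)(C)O[C@@](CC=C(C)C)(C3=O)[C@@]14OC1=C(CC=C(C)C)C(=O)C2=C(OC(C)(C)C=C2)C1=O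
F3 | step 14 | ent-caged ester, mirror image of F2 | C[Si](C)(C)CCOC(=O)C1=C[C@@]3(O[Si](C)(C)C(C)(C)C)C[C@@H]4C(C)(C)O[C@](CC=C(C)C)(C3=O)[C@]14OC1=C(CC=C(C)C)C(=O)C2=C(OC(C)(C)C=C2)C1=O
F4 | step 14 | caged acid: cage configured as in 21 with free bridgehead hydroxyl, free carboxylic acid on the alkene carbon and the bridgehead oxygen bound to C7 of the 6-prenylchromene-5,8-quinone | OC(=O)C1=C[C@]3(O)C[C@H]4C(C)(C)O[C@@](CC=C(C)C)(C3=O)[C@@]14OC1=C(CC=C(C)C)C(=O)C2=C(OC(C)(C)C=C2)C1=O
F5 | step 4 | 2,2-dimethyl-7-(2-methylbut-3-yn-2-yloxy)-2H-chromene-5,8-dione | C#CC(C)(C)OC1=CC(=O)C2=C(OC(C)(C)C=C2)C1=O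
F6 | step 4 | 2,2-dimethyl-7-(2-methylbut-3-en-2-yloxy)-2H-chromene-5,8-dione | C=CC(C)(C)OC1=CC(=O)C2=C(OC(C)(C)C=C2)C1=O
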